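## Retrosynthetic overview

1. The 2H-pyran ring is the only ring built and it is closed last: target ⇒ 3-prenyl-2,4,6-trihydroxybenzophenone + prenal (condensation, then oxa-6π electrocyclisation).
2. Prenyl group: C-alkylation of 2,4,6-trihydroxybenzophenone, which comes from its trimethyl ether by O-demethylation.
3. Key disconnection: the C(=O)–C(phenyl) bond. The aldehyde carbon of 2,4,6-trimethoxybenzaldehyde becomes an acyl anion equivalent (Breslow intermediate, NHC catalysis) and adds to benzyne; both carbons are electrophiles in their normal polarity.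
4. Both benzene rings are bought; the phenyl ring arrives as benzyne from 2-(trimethylsilyl)phenyl triflate.

Assumption: the target has no stereocentre and no stereogenic double bond, so it is achiral and no stereocontrol is needed.

## Route

Step 1
Reactants: 1 2,4,6-trimethoxybenzaldehyde; 2 2-(trimethylsilyl)phenyl trifluoromethanesulfonate
Product: 5 phenyl(2,4,6-trimethoxyphenyl)methanone, via benzyne 3 (not isolated), via Breslow intermediate 4 (not isolated)
Conditions: 2 (1.5 equiv, slow addition), 3-mesityl-5,6,7,8-tetrahydro-4H-cyclohepta[d]thiazol-3-ium perchlorate (10–20 mol%), K2CO3 (20–40 mol%), KF (3 equiv), 18-crown-6 (3 equiv), THF, 25 °C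
Reagents that add atoms: none
Why: NHC-catalysed hydroacylation of an aryne: the thiazolylidene adds to 1 to give Breslow intermediate 4, an acyl anion equivalent whose carbon attacks the electrophilic benzyne 3 released from 2 by fluoride, and proton transfer with loss of the carbene gives ketone 5, while the two ortho-methoxy groups block the competing benzoin dimerisation.

Step 2
Reactants: 5 phenyl(2,4,6-trimethoxyphenyl)methanone
Product: 6 phenyl(2,4,6-trihydroxyphenyl)methanone
Conditions: BBr3 (4 equiv), CH2Cl2, −78 °C → rt; then H2O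
Reagents that add atoms: none
Why: Lewis-acid cleavage of aryl methyl ethers: BBr3 binds each ether oxygen (the two ortho ones helped by chelation to the ketone), bromide removes the methyl group by SN2, and aqueous work-up frees the three phenols while the diaryl ketone is untouched.

Step 3
Reactants: 6 phenyl(2,4,6-trihydroxyphenyl)methanone; 7 prenyl bromide (1-bromo-3-methylbut-2-ene)
Product: 8 (2,4,6-trihydroxy-3-(3-methylbut-2-en-1-yl)phenyl)(phenyl)methanone
Conditions: 7 (1.0 equiv), 10% aq KOH, 0 °C → rt; then dil. HCl
Reagents that add atoms: none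
Why: C-alkylation of an ambident phloroglucinol phenoxide: in water the hydrogen-bonded phenoxide of 6 reacts with the allylic bromide at ring carbon (SN2), and because the two free ring positions are equivalent only one mono-C-prenyl product can form.

Step 4
Reactants: 8 (2,4,6-trihydroxy-3-(3-methylbut-2-en-1-yl)phenyl)(phenyl)methanone; 9 prenal (3-methylbut-2-enal)
Product: 11 (5,7-dihydroxy-2,2-dimethyl-8-(3-methylbut-2-en-1-yl)-2H-chromen-6-yl)(phenyl)methanone, via o-quinone methide 10 (not isolated)
Conditions: 9 (2 equiv), ethylenediammonium diacetate (EDDA, 20 mol%), xylene, 140 °C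
Reagents that add atoms: none
Why: Knoevenagel-type condensation followed by oxa-6π electrocyclisation: EDDA activates prenal as its iminium ion, the only free ring carbon of 8 attacks it, loss of water gives o-quinone methide 10, and its carbonyl oxygen para to the benzoyl group (the ortho oxygens stay tied up in the O–H···O=C chelate) closes the 2H-pyran.

## Compound list

1 | 2,4,6-trimethoxybenzaldehyde | COc1cc(OC)c(C=O)c(OC)c1 | starting material
2 | 2-(trimethylsilyl)phenyl trifluoromethanesulfonate | C[Si](C)(C)c1ccccc1OS(=O)(=O)C(F)(F)F | starting material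
3 | benzyne | C1=CC#CC=C1 | intermediate
4 | Breslow intermediate, (3-mesityl-3,4,5,6,7,8-hexahydro-2H-cyclohepta[d]thiazol-2-ylidene)(2,4,6-trimethoxyphenyl)methanol | COc1cc(OC)c(C(O)=C2SC3=C(CCCCC3)N2c2c(C)cc(C)cc2C)c(OC)c1 | intermediate
5 | phenyl(2,4,6-trimethoxyphenyl)methanone | COc1cc(OC)c(C(=O)c2ccccc2)c(OC)c1 | intermediate
6 | phenyl(2,4,6-trihydroxyphenyl)methanone | Oc1cc(O)c(C(=O)c2ccccc2)c(O)c1 | intermediate
7 | prenyl bromide (1-bromo-3-methylbut-2-ene) | CC(C)=CCBr | starting material
8 | (2,4,6-trihydroxy-3-(3-methylbut-2-en-1-yl)phenyl)(phenyl)methanone | CC(C)=CCc1c(O)cc(O)c(C(=O)c2ccccc2)c1O | intermediate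
9 | prenal (3-methylbut-2-enal) | CC(C)=CC=O | starting material
10 | o-quinone methide, 4-benzoyl-3,5-dihydroxy-2-(3-methylbut-2-en-1-yl)-6-(3-methylbut-2-en-1-ylidene)cyclohexa-2,4-dien-1-one | CC(C)=CCC1=C(O)C(C(=O)c2ccccc2)=C(O)C(=CC=C(C)C)C1=O | intermediate
11 | (5,7-dihydroxy-2,2-dimethyl-8-(3-methylbut-2-en-1-yl)-2H-chromen-6-yl)(phenyl)methanone | CC(C)=CCc1c(O)c(C(=O)c2ccccc2)c(O)c2c1OC(C)(C)C=C2 | target

## Step count and risks

Total step count: 4. Longest linear sequence: 4.

Three steps most likely to fail:

**Step 1 (aryne hydroacylation).** The reaction type is known, but a 2,6-dimethoxy aldehyde forms its Breslow intermediate slowly, so benzyne may be consumed by the free carbene first. The fallback keeps the reversed polarity but makes the acyl anion stoichiometric. It sets out from 1: propane-1,3-dithiol and BF3·OEt2 in CH2Cl2 give 2-(2,4,6-trimethoxyphenyl)-1,3-dithiane F1. Deprotonation with LiN(SiMe3)2 and Pd/NiXantphos-catalysed coupling with bromobenzene give 2-phenyl-2-(2,4,6-trimethoxyphenyl)-1,3-dithiane F2. MeI and CaCO3 in aqueous MeCN unmask the ketone, and the fallback comes back to the route at 5.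

**Step 4 (pyran closure, regiochemistry).** Closure through the oxygen ortho to the benzoyl group would give the regioisomeric chromene, and a mixture that needs chromatography is likely; I could not settle the ratio from precedent. The fallback fixes the ring oxygen before the ring is made. It sets out from 8: 3-chloro-3-methylbut-1-yne, K2CO3, KI and catalytic CuI in acetone alkylate the most acidic, non-chelated 4-OH to give (2,6-dihydroxy-4-((2-methylbut-3-yn-2-yl)oxy)-3-(3-methylbut-2-en-1-yl)phenyl)(phenyl)methanone F3. Ac2O, pyridine and DMAP cap the two remaining hydroxyls as 2-benzoyl-5-((2-methylbut-3-yn-2-yl)oxy)-4-(3-methylbut-2-en-1-yl)-1,3-phenylene diacetate F4. Heating in xylene at 140 °C brings about aromatic propargyl Claisen rearrangement to the only free ortho carbon, hydrogen shift and 6π closure; the former ether oxygen is then the only free phenol oxygen, so it alone can close the ring, giving 6-benzoyl-2,2-dimethyl-8-(3-methylbut-2-en-1-yl)-2H-chromene-5,7-diyl diacetate F5. K2CO3 in MeOH removes the acetates and the fallback comes back to the route at 11.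

**Step 3 (mono-C-prenylation).** Statistical over-alkylation (3,5-diprenyl and gem-diprenyl products) and some O-alkylation will hold the yield of 8 to a modest level. The fallback makes the over-alkylation productive. It sets out from 6: exhaustive C-prenylation with 7 (2.2 equiv, aq KOH, 0 °C) gives (2,4,6-trihydroxy-3,5-bis(3-methylbut-2-en-1-yl)phenyl)(phenyl)methanone F6. DDQ (1 equiv, benzene, reflux) then removes hydride from one benzylic CH2 to form 10, which closes to the pyran. The fallback comes back to the route at 11 and needs neither 8 nor 9; it carries the same closure-regiochemistry question as step 4.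

## Further compounds

F1 | step 1 | 2-(2,4,6-trimethoxyphenyl)-1,3-dithiane | COc1cc(OC)c(C2SCCCS2)c(OC)c1
F2 | step 1 | 2-phenyl-2-(2,4,6-trimethoxyphenyl)-1,3-dithiane | COc1cc(OC)c(C2(c3ccccc3)SCCCS2)c(OC)c1
F3 | step 4 | (2,6-dihydroxy-4-((2-methylbut-3-yn-2-yl)oxy)-3-(3-methylbut-2-en-1-yl)phenyl)(phenyl)methanone | CC(C)=CCc1c(OC(C)(C)C#C)cc(O)c(C(=O)c2ccccc2)c1O
F4 | step 4 | 2-benzoyl-5-((2-methylbut-3-yn-2-yl)oxy)-4-(3-methylbut-2-en-1-yl)-1,3-phenylene diacetate | CC(C)=CCc1c(OC(C)(C)C#C)cc(OC(C)=O)c(C(=O)c2ccccc2)c1OC(C)=O
F5 | step 4 | 6-benzoyl-2,2-dimethyl-8-(3-methylbut-2-en-1-yl)-2H-chromene-5,7-diyl diacetate | CC(C)=CCc1c(OC(C)=O)c(C(=O)c2ccccc2)c(OC(C)=O)c2c1OC(C)(C)C=C2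
F6 | step 3 | (2,4,6-trihydroxy-3,5-bis(3-methylbut-2-en-1-yl)phenyl)(phenyl)methanone | CC(C)=CCc1c(O)c(CC=C(C)C)c(O)c(C(=O)c2ccccc2)c1O
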